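Both 2,4-dihydroxyphenyl rings are cut back together to the two alkyne arms of an all-trans 2,4-diphenylcyclobutane-1,3-diyl bis(ynone). The feature exploited is the pair of ketone C=O groups that join C1 and C3 of the cyclobutane to aryl rings oxygenated at the ortho (C2') and para (C4') carbons. Each C=O activates a C≡C dienophile, and 1,1-dimethoxy-3-(trimethylsilyloxy)buta-1,3-diene delivers the other four ring carbons together with both oxygens. A double Diels–Alder reaction with loss of methanol forms four C–C bonds and both benzene rings in one operation. The cyclobutane core is made by directed double C–H phenylation and base epimerisation.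

Key step: step 8

Remark: "all-trans" means the C1/C3 carbonyl substituents lie on one face of the cyclobutane and the C2/C4 phenyl groups on the other; "all-cis" means all four on one face. The target and all main-route compounds are achiral. The commercial cis monoester 1 is assumed as starting material so that a single amide directs both phenylations.

Step 1
Reactants: 1 cis-3-(methoxycarbonyl)cyclobutane-1-carboxylic acid; 2 8-aminoquinoline
Product: 3 methyl cis-3-(quinolin-8-ylcarbamoyl)cyclobutane-1-carboxylate
Conditions: EDC·HCl, DMAP, CH2Cl2, rt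
Reagents that add atoms: none
Why: Carbodiimide-mediated amide coupling with DMAP as acyl-transfer catalyst acylates the weakly nucleophilic aniline nitrogen of 2 under non-enolising conditions, so the cis-1,3 relationship of 1 is carried over and no stereocentre is made.

Step 2
Reactants: 3 methyl cis-3-(quinolin-8-ylcarbamoyl)cyclobutane-1-carboxylate; 4 iodobenzene
Product: 5 methyl all-cis-2,4-diphenyl-3-(quinolin-8-ylcarbamoyl)cyclobutane-1-carboxylate
Conditions: Pd(OAc)2 (10 mol %), AgOAc (3 equiv), PhI (6 equiv), PhMe, 110 °C
Reagents that add atoms: iodobenzene (second equivalent of 4), Ic1ccccc1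
Why: In this 8-aminoquinoline-directed β-C(sp3)–H arylation, N,N-chelation holds divalent palladium on the amide face and cyclopalladation takes the methylene C–H cis to the amide at C2 and then at C4, each event consuming one molecule of PhI; oxidative addition of PhI to give tetravalent palladium and C–C reductive elimination with retention should place both new phenyl-bearing centres cis to the amide and to the cis ester, giving the all-cis ring.

Step 3
Reactants: 5 methyl all-cis-2,4-diphenyl-3-(quinolin-8-ylcarbamoyl)cyclobutane-1-carboxylate
Product: 6 methyl all-cis-3-[N-(tert-butoxycarbonyl)-N-(quinolin-8-yl)carbamoyl]-2,4-diphenylcyclobutane-1-carboxylate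
Conditions: Boc2O, DMAP, MeCN, 50 °C
Reagents that add atoms: di-tert-butyl dicarbonate, CC(C)(C)OC(=O)OC(=O)OC(C)(C)C
Why: DMAP-catalysed N-tert-butoxycarbonylation of the secondary amide should give a twisted, non-chelating N-acyl carbamate whose acyl C–N bond is activated towards alkoxide, and any partial epimerisation here is harmless because step 4 equilibrates the ring centres.

Step 4
Reactants: 6 methyl all-cis-3-[N-(tert-butoxycarbonyl)-N-(quinolin-8-yl)carbamoyl]-2,4-diphenylcyclobutane-1-carboxylate
Product: 8 dimethyl all-trans-2,4-diphenylcyclobutane-1,3-dicarboxylate, via all-cis dimethyl diester 7 (not isolated)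
Conditions: NaOMe, MeOH/THF, rt then 65 °C; aq. NH4Cl
Reagents that add atoms: methanol, CO
Why: Methoxide first cleaves the activated acyl–N bond (alcoholysis of an N-Boc amide) to give diester 7 and then, by reversible enolisation of both ester α-carbons, moves each ester to the face opposite its two phenyl neighbours, so C1 and C3 are set under thermodynamic control in favour of the least crowded all-trans isomer; methoxide is regenerated and methanol is the stoichiometric reagent.

Step 5
Reactants: 8 dimethyl all-trans-2,4-diphenylcyclobutane-1,3-dicarboxylate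
Product: 9 all-trans N1,N3-dimethoxy-N1,N3-dimethyl-2,4-diphenylcyclobutane-1,3-dicarboxamide
Conditions: MeNH(OMe)·HCl (3 equiv), i-PrMgCl (6 equiv), THF, −20 to 0 °C
Reagents that add atoms: N,O-dimethylhydroxylamine hydrochloride, CNOC.Cl; N,O-dimethylhydroxylamine hydrochloride (second equivalent), CNOC.Cl
Why: Direct ester-to-Weinreb-amide aminolysis by the chloromagnesium amide of N,O-dimethylhydroxylamine, one molecule per ester, uses a weakly basic nucleophile at low temperature, so the thermodynamically preferred all-trans centres should not be disturbed.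

Step 6
Reactants: 9 all-trans N1,N3-dimethoxy-N1,N3-dimethyl-2,4-diphenylcyclobutane-1,3-dicarboxamide; 10 ethynylmagnesium bromide
Product: 11 all-trans 1,1'-(2,4-diphenylcyclobutane-1,3-diyl)bis(prop-2-yn-1-one)
Conditions: HC≡CMgBr (0.5 M in THF, 5 equiv), THF, 0 °C to rt; inverse quench into cold 1 M HCl
Reagents that add atoms: ethynylmagnesium bromide (second equivalent of 10), C#C[Mg]Br
Why: In this Weinreb ketone synthesis one acetylide adds to each amide to give a magnesium-chelated tetrahedral intermediate that survives until the quench, and inverse addition into cold acid protonates the released N,O-dimethylhydroxylamine so that it cannot add to the new ynones, while the ring centres stay all-trans.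

Step 7
Reactants: 12 4,4-dimethoxybut-3-en-2-one
Product: 13 1,1-dimethoxy-3-(trimethylsilyloxy)buta-1,3-diene
Conditions: Me3SiCl, Et3N, ZnCl2 (cat.), PhMe, 40 °C; filtration and distillation
Reagents that add atoms: chlorotrimethylsilane, C[Si](C)(C)Cl
Why: Soft enolisation and O-silylation (silyl enol ether formation) at the acetyl CH3, the only enolisable position, should give the electron-rich diene, which is distilled and used fresh.

Step 8
Reactants: 11 all-trans 1,1'-(2,4-diphenylcyclobutane-1,3-diyl)bis(prop-2-yn-1-one); 13 1,1-dimethoxy-3-(trimethylsilyloxy)buta-1,3-diene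
Product: 16 all-trans 1,3-bis(4-hydroxy-2-methoxybenzoyl)-2,4-diphenylcyclobutane, via bis(cyclohexa-1,4-diene) cycloadduct 14 (not isolated), via bis(aryl trimethylsilyl ether) 15 (not isolated)
Conditions: 13 (4 equiv), PhMe, rt to 60 °C; then 1 M HCl, THF, rt
Reagents that add atoms: 1,1-dimethoxy-3-(trimethylsilyloxy)buta-1,3-diene (second equivalent of 13), COC(OC)=CC(=C)O[Si](C)(C)C
Why: The reaction is a normal-electron-demand, asynchronous [4+2] cycloaddition in which the HOMO of diene 13 meets the LUMO of each C≡C–C=O unit, one molecule of 13 per ynone arm: C4 of the diene (its CH2 end, the most nucleophilic carbon) attacks the terminal alkyne carbon and C1 (the dimethoxy-bearing carbon) closes onto the carbonyl-bound alkyne carbon, giving bis(cyclohexa-1,4-diene) 14. Each ring of 14 then loses methanol from the gem-dimethoxy carbon and the doubly allylic CH2 to give aryl silyl ether 15, and dilute acid removes the trimethylsilyl groups. The closest known reaction type is the Diels–Alder/aromatisation of propiolates and ynones with 1,1-dialkoxy-3-silyloxybutadienes, which gives 2-alkoxy-4-hydroxyaryl carbonyl compounds. Both benzene rings close by intermolecular [4+2] cycloaddition, each from four diene carbons and two alkyne carbons with two new C–C bonds per ring. No stereocentre is created, and the four cyclobutane centres are untouched under these neutral conditions and already sit in the thermodynamically preferred all-trans arrangement. The step needs regioselectivity (oxygen ortho and para to the carbonyl), which the matched polarisation of the ynone terminal carbon and diene C4 secures, and complete reaction of both arms, which the excess of 13 secures.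

Step 9
Reactants: 16 all-trans 1,3-bis(4-hydroxy-2-methoxybenzoyl)-2,4-diphenylcyclobutane
Product: 17 all-trans 1,3-bis(2,4-dihydroxybenzoyl)-2,4-diphenylcyclobutane (target, CNP0398987.1)
Conditions: BCl3 (1 M in CH2Cl2, 6 equiv), CH2Cl2, −78 to 0 °C; then H2O
Reagents that add atoms: none
Why: In this chelation-assisted aryl methyl ether cleavage BCl3 binds the ketone oxygen and the neighbouring methoxy oxygen, chloride removes the methyl group by SN2 to leave a six-membered aryloxyboron chelate that water hydrolyses to the ortho phenol, the free para phenols are only borylated and released on work-up, and the cold, non-basic conditions should leave the four ring centres untouched.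

Compound list
1 | cis-3-(methoxycarbonyl)cyclobutane-1-carboxylic acid | COC(=O)[C@H]1C[C@@H](C(O)=O)C1 | starting material
2 | 8-aminoquinoline | Nc1cccc2cccnc12 | starting material
3 | methyl cis-3-(quinolin-8-ylcarbamoyl)cyclobutane-1-carboxylate | COC(=O)[C@H]1C[C@@H](C(=O)Nc2cccc3cccnc23)C1 | intermediate
4 | iodobenzene | Ic1ccccc1 | starting material
5 | methyl all-cis-2,4-diphenyl-3-(quinolin-8-ylcarbamoyl)cyclobutane-1-carboxylate | COC(=O)[C@H]1[C@@H](c2ccccc2)[C@@H](C(=O)Nc2cccc3cccnc23)[C@H]1c1ccccc1 | intermediate
6 | methyl all-cis-3-[N-(tert-butoxycarbonyl)-N-(quinolin-8-yl)carbamoyl]-2,4-diphenylcyclobutane-1-carboxylate | COC(=O)[C@H]1[C@@H](c2ccccc2)[C@@H](C(=O)N(C(=O)OC(C)(C)C)c2cccc3cccnc23)[C@H]1c1ccccc1 | intermediate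
7 | dimethyl all-cis-2,4-diphenylcyclobutane-1,3-dicarboxylate | COC(=O)[C@H]1[C@@H](c2ccccc2)[C@@H](C(=O)OC)[C@H]1c1ccccc1 | intermediate
8 | dimethyl all-trans-2,4-diphenylcyclobutane-1,3-dicarboxylate | COC(=O)[C@H]1[C@H](c2ccccc2)[C@@H](C(=O)OC)[C@@H]1c1ccccc1 | intermediate
9 | all-trans N1,N3-dimethoxy-N1,N3-dimethyl-2,4-diphenylcyclobutane-1,3-dicarboxamide | CON(C)C(=O)[C@H]1[C@H](c2ccccc2)[C@@H](C(=O)N(C)OC)[C@@H]1c1ccccc1 | intermediate
10 | ethynylmagnesium bromide | C#C[Mg]Br | starting material
11 | all-trans 1,1'-(2,4-diphenylcyclobutane-1,3-diyl)bis(prop-2-yn-1-one) | C#CC(=O)[C@H]1[C@H](c2ccccc2)[C@@H](C(=O)C#C)[C@@H]1c1ccccc1 | intermediate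
12 | 4,4-dimethoxybut-3-en-2-one | COC(OC)=CC(C)=O | starting material
13 | 1,1-dimethoxy-3-(trimethylsilyloxy)buta-1,3-diene | COC(OC)=CC(=C)O[Si](C)(C)C | intermediate
14 | all-trans 1,3-bis[6,6-dimethoxy-4-(trimethylsilyloxy)cyclohexa-1,4-diene-1-carbonyl]-2,4-diphenylcyclobutane | COC1(OC)C=C(O[Si](C)(C)C)CC=C1C(=O)[C@H]1[C@H](c2ccccc2)[C@@H](C(=O)C2=CCC(O[Si](C)(C)C)=CC2(OC)OC)[C@@H]1c1ccccc1 | intermediate
15 | all-trans 1,3-bis[2-methoxy-4-(trimethylsilyloxy)benzoyl]-2,4-diphenylcyclobutane | COc1cc(O[Si](C)(C)C)ccc1C(=O)[C@H]1[C@H](c2ccccc2)[C@@H](C(=O)c2ccc(O[Si](C)(C)C)cc2OC)[C@@H]1c1ccccc1 | intermediate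
16 | all-trans 1,3-bis(4-hydroxy-2-methoxybenzoyl)-2,4-diphenylcyclobutane | COc1cc(O)ccc1C(=O)[C@H]1[C@H](c2ccccc2)[C@@H](C(=O)c2ccc(O)cc2OC)[C@@H]1c1ccccc1 | intermediate
17 | all-trans 1,3-bis(2,4-dihydroxybenzoyl)-2,4-diphenylcyclobutane | O=C(c1ccc(O)cc1O)[C@H]1[C@H](c2ccccc2)[C@@H](C(=O)c2ccc(O)cc2O)[C@@H]1c1ccccc1 | target

Total step count: 9. Longest linear sequence: 8 steps (steps 1–6, 8 and 9); step 7 is a one-step side branch that supplies the diene.

Steps most likely to fail

Step 8. The second cycloaddition may lag behind the first, or the diene may be used up by hydrolysis or by open-chain Michael-type addition to the ynone without ring closure, leaving mono-arene or acyclic material. The fallback gives up de novo ring construction and brings the arenes in ready-made. Setting out from bis(Weinreb amide) 9, addition of commercial 2,4-dimethoxyphenylmagnesium bromide (THF, 0 °C to rt, acid quench) should give all-trans 1,3-bis(2,4-dimethoxybenzoyl)-2,4-diphenylcyclobutane F1. Exhaustive O-demethylation with BBr3 (CH2Cl2, −78 °C to rt) would then come back to the route at target 17.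

Step 2. The second C–H insertion may stall as the fourth cis substituent goes in, because the all-cis ring becomes very crowded, leaving mono-phenylated material. The fallback never makes the all-cis tetrasubstituted ring; it places an epimerisation between two separate phenylations. Setting out from 3, phenylation with a limited amount of PhI (1.2 equiv; Pd(OAc)2, AgOAc, PhMe, 80 °C) should stop at methyl all-cis-2-phenyl-3-(quinolin-8-ylcarbamoyl)cyclobutane-1-carboxylate F2 (racemic). NaOMe in MeOH at rt should then epimerise only the more acidic ester-bearing carbon and give methyl 2-phenyl-3-(quinolin-8-ylcarbamoyl)cyclobutane-1-carboxylate F3 (ester trans to the phenyl group and the amide). A second directed phenylation at the remaining methylene would give methyl 2,4-diphenyl-3-(quinolin-8-ylcarbamoyl)cyclobutane-1-carboxylate F4 (both phenyl groups cis to the amide, ester trans). Boc2O/DMAP would convert it into methyl 3-[N-(tert-butoxycarbonyl)-N-(quinolin-8-yl)carbamoyl]-2,4-diphenylcyclobutane-1-carboxylate F5. NaOMe/MeOH at 65 °C would cleave the activated amide to dimethyl 2,4-diphenylcyclobutane-1,3-dicarboxylate F6 (one ester cis and one trans to the phenyl groups, not isolated) and epimerise the remaining centre, coming back to the route at 8.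

Step 4. Methoxide may attack the carbamate carbonyl in place of the hindered acyl carbonyl, so that the Boc group is lost and the amide is regenerated, or step 3 may not activate the crowded amide at all. The fallback removes the auxiliary under Lewis acid without N-activation. Setting out from 5, solvolysis with BF3·OEt2 in MeOH (100 °C, sealed tube) should give the all-cis diester 7, this time isolated, and NaOMe/MeOH at 65 °C would then epimerise it, coming back to the route at 8. No compound outside the list is made on this detour (entry F0).

Further compounds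
F1 | step 8 | all-trans 1,3-bis(2,4-dimethoxybenzoyl)-2,4-diphenylcyclobutane | O=C(c1ccc(OC)cc1OC)[C@H]1[C@H](c2ccccc2)[C@@H](C(=O)c2ccc(OC)cc2OC)[C@@H]1c1ccccc1
F2 | step 2 | methyl all-cis-2-phenyl-3-(quinolin-8-ylcarbamoyl)cyclobutane-1-carboxylate (racemic, one enantiomer drawn) | COC(=O)[C@H]1[C@@H](c2ccccc2)[C@@H](C(=O)Nc2cccc3cccnc23)C1
F3 | step 2 | methyl 2-phenyl-3-(quinolin-8-ylcarbamoyl)cyclobutane-1-carboxylate, ester trans to phenyl and amide, phenyl cis to amide (racemic, one enantiomer drawn) | COC(=O)[C@@H]1[C@@H](c2ccccc2)[C@@H](C(=O)Nc2cccc3cccnc23)C1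
F4 | step 2 | methyl 2,4-diphenyl-3-(quinolin-8-ylcarbamoyl)cyclobutane-1-carboxylate, both phenyls cis to the amide, ester trans | COC(=O)[C@@H]1[C@@H](c2ccccc2)[C@@H](C(=O)Nc2cccc3cccnc23)[C@H]1c1ccccc1
F5 | step 2 | methyl 3-[N-(tert-butoxycarbonyl)-N-(quinolin-8-yl)carbamoyl]-2,4-diphenylcyclobutane-1-carboxylate, both phenyls cis to the acyl carbamate, ester trans | COC(=O)[C@@H]1[C@@H](c2ccccc2)[C@@H](C(=O)N(C(=O)OC(C)(C)C)c2cccc3cccnc23)[C@H]1c1ccccc1
F6 | step 2 | dimethyl 2,4-diphenylcyclobutane-1,3-dicarboxylate, C1 ester trans and C3 ester cis to both phenyls | COC(=O)[C@@H]1[C@@H](c2ccccc2)[C@@H](C(=O)OC)[C@H]1c1ccccc1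
F0 | step 4 | none | none
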